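The synthesis rests on disconnecting C3–C4 of the oxolane (numbered O1, C2 carrying the ketone chain, C5 carrying butyl). The two stereocentres C2 and C5 are both bonded to O1, so opening that bond leaves an acyclic ether in which each stereocentre is a vinyl-bearing carbinol carbon that can be fixed before any ring exists. The key step, ring-closing olefin metathesis, couples the two vinyl groups, creates C3=C4 and closes the five-membered ring in one operation without touching either centre. Its precursor is the bis-allylic ether 11: a (3R)-hept-1-en-3-yl group and a (3S)-pent-4-enyl unit bearing a silyl-protected hydroxyethyl arm, joined through oxygen.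

Key step: step 7

Remark (assumption on the chemistry): the (Ra,Rc,Rc) enantiomer of the phosphoramidite L [O,O′-(1,1′-binaphthalene-2,2′-diyl) N,N-bis(1-phenylethyl)phosphoramidite] is taken as the one that directs an alkoxide to the face of an aliphatic (E)-allyl unit giving the (3S) ether; should a trial with a simple alkoxide show the opposite sense, the (Sa,Sc,Sc) ligand is used and nothing else changes.

Step 1
Reactants: 1 (±)-hept-1-en-3-ol
Product: 2 (3R)-hept-1-en-3-ol (the enantiomer left unacylated)
Conditions: Novozym 435 (immobilised Candida antarctica lipase B), vinyl acetate, hexane, 30 °C, stopped somewhat past half conversion; chromatography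
Reagents that add atoms: none
Why: Lipase-catalysed kinetic resolution by enantioselective transesterification, in which, following Kazlauskas' rule, the enzyme should acylate the (S)-alcohol (vinyl in the medium pocket, butyl in the large one), so the (R)-alcohol stays behind with enantiopurity that rises as conversion passes one half, fixing the later C5 centre by selection.

Step 2
Reactants: 3 but-3-yn-1-ol
Product: 4 (but-3-yn-1-yloxy)(tert-butyl)dimethylsilane
Conditions: TBSCl, imidazole, CH2Cl2, 0 °C → rt
Reagents that add atoms: tert-butylchlorodimethylsilane (TBSCl), CC(C)(C)[Si](C)(C)Cl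
Why: Silyl ether formation at the primary hydroxyl with imidazole as base and silyl-transfer agent, the terminal alkyne being inert under these conditions.

Step 3
Reactants: 4 (but-3-yn-1-yloxy)(tert-butyl)dimethylsilane
Product: 6 5-{[tert-butyl(dimethyl)silyl]oxy}pent-2-yn-1-ol, via lithium acetylide 5 (not isolated)
Conditions: n-BuLi, THF, −78 °C; (CH2O)n, −78 °C → rt; aq NH4Cl
Reagents that add atoms: paraformaldehyde (as formaldehyde), C=O
Why: Acetylide hydroxymethylation, in which n-BuLi removes the acidic alkyne proton and the lithium acetylide adds to formaldehyde released from the polymer, while the silyl ether is stable to the base at low temperature.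

Step 4
Reactants: 6 5-{[tert-butyl(dimethyl)silyl]oxy}pent-2-yn-1-ol
Product: 7 (2E)-5-{[tert-butyl(dimethyl)silyl]oxy}pent-2-en-1-ol
Conditions: NaAlH2(OCH2CH2OMe)2 (Red-Al), THF, 0 °C → rt; aq potassium sodium tartrate
Reagents that add atoms: none
Why: Hydroxyl-directed trans-hydroalumination of a propargylic alcohol, in which the aluminium bound to the alkoxide delivers hydride intramolecularly and protonolysis of the alkenylaluminate should give the (E)-alkene only, which the next steps need as a single geometry.

Step 5
Reactants: 7 (2E)-5-{[tert-butyl(dimethyl)silyl]oxy}pent-2-en-1-ol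
Product: 8 tert-butyl (2E)-5-{[tert-butyl(dimethyl)silyl]oxy}pent-2-en-1-yl carbonate
Conditions: Boc2O, Bu4NHSO4 (cat.), aq NaOH, CH2Cl2, 0 °C → rt
Reagents that add atoms: di-tert-butyl dicarbonate (Boc2O), CC(C)(C)OC(=O)OC(=O)OC(C)(C)C
Why: O-Alkoxycarbonylation of the primary allylic alcohol under phase-transfer catalysis, the tert-butyl carbonate being chosen because on ionisation it releases only tert-butoxide, which is too hindered to compete with the alkoxide nucleophile of step 6.

Step 6
Reactants: 2 (3R)-hept-1-en-3-ol; 8 tert-butyl (2E)-5-{[tert-butyl(dimethyl)silyl]oxy}pent-2-en-1-yl carbonate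
Product: 11 tert-butyl{[(3S)-3-{[(3R)-hept-1-en-3-yl]oxy}pent-4-en-1-yl]oxy}dimethylsilane, via lithium alkoxide 9 (not isolated), via monovalent copper alkoxide 10 (not isolated)
Conditions: 2, n-BuLi, THF, 0 °C; CuI, rt; then 8, [Ir(cod)Cl]2 (cat.), (Ra,Rc,Rc)-L (cat.), THF, rt; aq NH4Cl
Reagents that add atoms: none
Why: Iridium-catalysed asymmetric allylic etherification, in which the cyclometallated monovalent iridium–phosphoramidite complex ionises 8 (loss of CO2 and tert-butoxide) to an allyl complex and the soft copper alkoxide 10 attacks its substituted terminus from the face away from the metal, so the branched ether should form with the new (3S) C–O centre set by the ligand (catalyst control over the remote centre of the nucleophile), while the (3R) centre of 2 is carried over unchanged because its C–O bond is never broken.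

Step 7
Reactants: 11 tert-butyl{[(3S)-3-{[(3R)-hept-1-en-3-yl]oxy}pent-4-en-1-yl]oxy}dimethylsilane
Product: 12 tert-butyl{2-[(2S,5R)-5-butyl-2,5-dihydrofuran-2-yl]ethoxy}dimethylsilane
Conditions: second-generation Grubbs catalyst RuCl2(=CHPh)(PCy3)(H2IMes) (cat.), CH2Cl2 (high dilution), 40 °C
Reagents that add atoms: none
Why: Ring-closing olefin metathesis by the Chauvin mechanism: the ruthenium benzylidene exchanges with one terminal vinyl group of 11, the new alkylidene adds across the second vinyl group in an intramolecular [2+2] step to give a ruthenacyclobutane, and cycloreversion releases the ring alkene C3=C4 while the ruthenium methylidene formed loses ethene on the next turnover. The closest known reaction type is the metathesis closure of diallyl and bis-allylic ethers to 2,5-dihydrofurans, one of the fastest closures of this kind. The ring closes as a five-membered ring by coupling two monosubstituted alkenes held in a 1,6-relationship through O1, so neither strain nor large-ring entropy opposes it. No stereocentre is created: C2 (S) and C5 (R) enter as allylic C–O carbons whose bonds take no part, so the cis relationship fixed in steps 1 and 6 should simply be preserved. The selectivity required is cyclisation over intermolecular metathesis and over alkene migration by ruthenium hydride species; the short tether and dilution secure the first, the short reaction time of a fast five-membered closure the second, and the escape of ethene makes the step irreversible.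

Step 8
Reactants: 12 tert-butyl{2-[(2S,5R)-5-butyl-2,5-dihydrofuran-2-yl]ethoxy}dimethylsilane
Product: 13 tert-butyl{2-[(2R,5R)-5-butyloxolan-2-yl]ethoxy}dimethylsilane
Conditions: H2 (1 atm), PtO2 (cat.), EtOAc, rt
Reagents that add atoms: none
Why: Heterogeneous catalytic hydrogenation of the cis-disubstituted ring alkene, run over platinum in a neutral solvent to limit alkene migration towards the enol ether and allylic C–O hydrogenolysis, so both centres stay as they are (the C2 descriptor changes from S to R only because C3 loses its priority over the side chain once it is saturated).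

Step 9
Reactants: 13 tert-butyl{2-[(2R,5R)-5-butyloxolan-2-yl]ethoxy}dimethylsilane
Product: 14 2-[(2R,5R)-5-butyloxolan-2-yl]ethan-1-ol
Conditions: Bu4NF, THF, 0 °C → rt; aq NH4Cl
Reagents that add atoms: none
Why: Fluoride-mediated desilylation driven by the strength of the Si–F bond, to which the dialkyl ether ring is inert.

Step 10
Reactants: 14 2-[(2R,5R)-5-butyloxolan-2-yl]ethan-1-ol
Product: 15 [(2R,5R)-5-butyloxolan-2-yl]acetaldehyde
Conditions: Dess–Martin periodinane, pyridine, CH2Cl2, 0 °C → rt; used without storage
Reagents that add atoms: none
Why: Dess–Martin oxidation of a primary alcohol, which stops at the aldehyde and is run buffered and non-basic so that the β-alkoxy aldehyde neither over-oxidises nor eliminates across C2.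

Step 11
Reactants: 15 [(2R,5R)-5-butyloxolan-2-yl]acetaldehyde; 16 1-bromotetradecane
Product: 18 1-[(2R,5R)-5-butyloxolan-2-yl]hexadecan-2-ol (both carbinol epimers), via tetradecylmagnesium bromide 17 (not isolated)
Conditions: 16, Mg turnings (I2-activated), THF, reflux; cooled to −78 °C, 15 added, → 0 °C; aq NH4Cl
Reagents that add atoms: none
Why: Grignard addition to an aldehyde, carried out cold with the reagent in excess to favour 1,2-addition over enolisation, the uncontrolled new carbinol centre being of no consequence because step 12 removes it.

Step 12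
Reactants: 18 1-[(2R,5R)-5-butyloxolan-2-yl]hexadecan-2-ol
Product: 19 1-[(2R,5R)-5-butyloxolan-2-yl]hexadecan-2-one (target)
Conditions: Dess–Martin periodinane, pyridine, CH2Cl2, 0 °C → rt
Reagents that add atoms: none
Why: Dess–Martin oxidation of the secondary alcohol to the ketone under mild buffered conditions, which avoid the base-induced retro-oxa-Michael opening of the β-alkoxy ketone that could epimerise C2.

Compound list
1 | (±)-hept-1-en-3-ol | CCCCC(O)C=C | starting material
2 | (3R)-hept-1-en-3-ol | CCCC[C@@H](O)C=C | intermediate
3 | but-3-yn-1-ol | OCCC#C | starting material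
4 | (but-3-yn-1-yloxy)(tert-butyl)dimethylsilane | CC(C)(C)[Si](C)(C)OCCC#C | intermediate
5 | (4-{[tert-butyl(dimethyl)silyl]oxy}but-1-yn-1-yl)lithium | CC(C)(C)[Si](C)(C)OCCC#C[Li] | intermediate (not isolated)
6 | 5-{[tert-butyl(dimethyl)silyl]oxy}pent-2-yn-1-ol | CC(C)(C)[Si](C)(C)OCCC#CCO | intermediate
7 | (2E)-5-{[tert-butyl(dimethyl)silyl]oxy}pent-2-en-1-ol | CC(C)(C)[Si](C)(C)OCC/C=C/CO | intermediate
8 | tert-butyl (2E)-5-{[tert-butyl(dimethyl)silyl]oxy}pent-2-en-1-yl carbonate | CC(C)(C)[Si](C)(C)OCC/C=C/COC(=O)OC(C)(C)C | intermediate
9 | lithium (3R)-hept-1-en-3-olate | CCCC[C@@H](O[Li])C=C | intermediate (not isolated)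
10 | monovalent copper (3R)-hept-1-en-3-olate | CCCC[C@@H](O[Cu])C=C | intermediate (not isolated)
11 | tert-butyl{[(3S)-3-{[(3R)-hept-1-en-3-yl]oxy}pent-4-en-1-yl]oxy}dimethylsilane | CC(C)(C)[Si](C)(C)OCC[C@@H](C=C)O[C@@H](C=C)CCCC | intermediate
12 | tert-butyl{2-[(2S,5R)-5-butyl-2,5-dihydrofuran-2-yl]ethoxy}dimethylsilane (cis) | CC(C)(C)[Si](C)(C)OCC[C@H]1C=C[C@@H](CCCC)O1 | intermediate
13 | tert-butyl{2-[(2R,5R)-5-butyloxolan-2-yl]ethoxy}dimethylsilane (cis) | CC(C)(C)[Si](C)(C)OCC[C@H]1CC[C@@H](CCCC)O1 | intermediate
14 | 2-[(2R,5R)-5-butyloxolan-2-yl]ethan-1-ol | OCC[C@H]1CC[C@@H](CCCC)O1 | intermediate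
15 | [(2R,5R)-5-butyloxolan-2-yl]acetaldehyde | O=CC[C@H]1CC[C@@H](CCCC)O1 | intermediate
16 | 1-bromotetradecane | CCCCCCCCCCCCCCBr | starting material
17 | tetradecylmagnesium bromide | CCCCCCCCCCCCCC[Mg]Br | intermediate (not isolated)
18 | 1-[(2R,5R)-5-butyloxolan-2-yl]hexadecan-2-ol (carbinol epimers) | CCCCCCCCCCCCCCC(O)C[C@H]1CC[C@@H](CCCC)O1 | intermediate
19 | 1-[(2R,5R)-5-butyloxolan-2-yl]hexadecan-2-one (cis) | CCCCCCCCCCCCCCC(=O)C[C@H]1CC[C@@H](CCCC)O1 | target

Total step count: 12.
Longest linear sequence: 11 steps (3 → 19 through steps 2 to 12); the branch from 1 joins at step 6.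

Steps most likely to fail

Step 6. What may go wrong: the hindered secondary alkoxide may attack the unsubstituted allyl terminus, the catalyst may fail to override the existing centre so that facial selectivity is poor, or alkoxide exchange at the carbonate carbonyl may consume both partners. Fallback (sets out from 7 and 2, returns at 11): the new centre is made beforehand and transferred stereospecifically instead of being induced by the catalyst.
- Sharpless asymmetric epoxidation of 7 (Ti(OiPr)4, L-(+)-diethyl tartrate, t-BuOOH, 4 Å sieves, CH2Cl2, −20 °C) should give [(2S,3S)-3-(2-{[tert-butyl(dimethyl)silyl]oxy}ethyl)oxiran-2-yl]methanol F1.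
- I2, PPh3 and imidazole convert it into tert-butyl{2-[(2S,3R)-3-(iodomethyl)oxiran-2-yl]ethoxy}dimethylsilane F2.
- Zn in EtOH opens F2 reductively to (3S)-5-{[tert-butyl(dimethyl)silyl]oxy}pent-1-en-3-ol F3; the carbinol C–O bond is untouched.
- Boc2O under the conditions of step 5 gives tert-butyl (3S)-5-{[tert-butyl(dimethyl)silyl]oxy}pent-1-en-3-yl carbonate F4.
- RhCl(PPh3)3 modified with P(OMe)3 couples F4 in THF with the copper alkoxide 10 (from 2, LiN(SiMe3)2 and CuI). This is an enantiospecific rhodium-catalysed allylic etherification that proceeds with net retention at the branched carbon and so delivers 11.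

Step 11. What may go wrong: enolisation of the β-alkoxy aldehyde by the basic Grignard reagent followed by β-elimination that opens the ring, or reduction of the aldehyde by β-hydride transfer from the long-chain reagent. Fallback (sets out from 15, returns at 19): the electrophile is changed from an aldehyde to an amide, so the ketone arises by acyl substitution and steps 11 and 12 are both replaced.
- Pinnick oxidation (NaClO2, NaH2PO4, 2-methylbut-2-ene, t-BuOH/H2O) gives [(2R,5R)-5-butyloxolan-2-yl]acetic acid F5.
- Coupling with MeNH(OMe)·HCl (EDC·HCl, i-Pr2NEt, CH2Cl2) gives 2-[(2R,5R)-5-butyloxolan-2-yl]-N-methoxy-N-methylacetamide F6.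
- Addition of 17 in THF at 0 °C forms a chelated tetrahedral intermediate that collapses to 19 only on acidic work-up.

Step 8. What may go wrong: migration of the ring double bond on the metal surface into the enol ether position before reduction, which would erase C2 or C5, or hydrogenolysis of an allylic C–O bond. Fallback (sets out from 12, returns at 13): the reduction is taken off the metal surface altogether. Diimide, generated in the flask from 2-nitrobenzenesulfonohydrazide and Et3N in CH2Cl2 at rt, transfers two hydrogens in a concerted syn fashion and can neither isomerise the alkene nor cleave C–O bonds. This fallback passes through no new compound (F0).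

Further compounds
F1 | step 6 | [(2S,3S)-3-(2-{[tert-butyl(dimethyl)silyl]oxy}ethyl)oxiran-2-yl]methanol | CC(C)(C)[Si](C)(C)OCC[C@@H]1O[C@H]1CO
F2 | step 6 | tert-butyl{2-[(2S,3R)-3-(iodomethyl)oxiran-2-yl]ethoxy}dimethylsilane | CC(C)(C)[Si](C)(C)OCC[C@@H]1O[C@H]1CI
F3 | step 6 | (3S)-5-{[tert-butyl(dimethyl)silyl]oxy}pent-1-en-3-ol | CC(C)(C)[Si](C)(C)OCC[C@H](O)C=C
F4 | step 6 | tert-butyl (3S)-5-{[tert-butyl(dimethyl)silyl]oxy}pent-1-en-3-yl carbonate | CC(C)(C)[Si](C)(C)OCC[C@H](OC(=O)OC(C)(C)C)C=C
F5 | step 11 | [(2R,5R)-5-butyloxolan-2-yl]acetic acid | OC(=O)C[C@H]1CC[C@@H](CCCC)O1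
F6 | step 11 | 2-[(2R,5R)-5-butyloxolan-2-yl]-N-methoxy-N-methylacetamide | CON(C)C(=O)C[C@H]1CC[C@@H](CCCC)O1
F0 | step 8 | none | none
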